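The route rests on cutting the O1–C2 ether bond of ring C of the upper (fisetinidol) unit. The precursor is an open-chain tertiary allylic alcohol whose C4 already carries ring A with its free ortho-phenol, the whole catechin unit (through C6 of ring D) and the styryl arm C3=C2–ring B. The key step exploits that C2–C3–C4 lies between the electron-rich rings A and B: a chiral N-triflylphosphoramide ionises C4–OH to the allyl cation and the ring-A phenol closes onto benzylic C2 inside the chiral ion pair, forming ring C and the C2 stereocentre in one operation. As C2, C3 and C4 are all-trans, hydroboration of the new C3=C4 bond then sets C3 and C4 from C2.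

Key step: step 6

Assumption: the catalyst enantiomer that delivers the (2S)-chromene 12 can be assigned by a test reaction.
Remark: the target is fisetinidol-(4α→6)-catechin, (2R,3S,4S) in the upper unit and (2R,3S) in the lower unit; compounds 1, 5 and 6 are commercial.
Remark: alcohol 11 ionises very easily, so it is handled on base-washed glassware and used crude.

Step 1
Reactants: 1 (+)-catechin
Product: 2 5,7,3',4'-tetra-O-benzylcatechin
Conditions: BnBr, K2CO3, DMF, 0 °C to rt, N2
Reagents that add atoms: benzyl bromide, BrCc1ccccc1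
Why: Williamson ether synthesis, in which the carbonate base benzylates only the four phenols (far more acidic than the C3 alcohol) and leaves both stereocentres untouched.

Step 2
Reactants: 2 5,7,3',4'-tetra-O-benzylcatechin
Product: 3 8-bromo-5,7,3',4'-tetra-O-benzylcatechin
Conditions: NBS (1.0 equiv), CH2Cl2, −78 °C to rt
Reagents that add atoms: N-bromosuccinimide, O=C1CCC(=O)N1Br
Why: Electrophilic aromatic bromination, in which C8 is the most reactive position of the phloroglucinol-type ring D of catechin ethers, so one equivalent should cap C8 selectively.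

Step 3
Reactants: 3 8-bromo-5,7,3',4'-tetra-O-benzylcatechin
Product: 4 8-bromo-6-iodo-5,7,3',4'-tetra-O-benzylcatechin
Conditions: NIS (1.1 equiv), DMF, 0 °C to rt, dark
Reagents that add atoms: N-iodosuccinimide, O=C1CCC(=O)N1I
Why: Electrophilic aromatic iodination, in which C6 (between the two benzyloxy groups) is the only strongly activated position left once C8 is capped, and the iodide installed there can later be exchanged in the presence of the bromide.

Step 4
Reactants: 5 1-[4-(benzyloxy)-2-hydroxyphenyl]ethanone, 6 3,4-bis(benzyloxy)benzaldehyde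
Product: 7 (E)-1-[4-(benzyloxy)-2-hydroxyphenyl]-3-[3,4-bis(benzyloxy)phenyl]prop-2-en-1-one
Conditions: KOH, EtOH, rt; aq. HCl work-up
Reagents that add atoms: none
Why: Claisen–Schmidt condensation, in which the acetophenone enolate adds to the non-enolisable aldehyde and dehydration should give the thermodynamically favoured (E)-enone.

Step 5
Reactants: 7 (E)-1-[4-(benzyloxy)-2-hydroxyphenyl]-3-[3,4-bis(benzyloxy)phenyl]prop-2-en-1-one, 4 8-bromo-6-iodo-5,7,3',4'-tetra-O-benzylcatechin
Product: 11 (E)-1-[4-(benzyloxy)-2-hydroxyphenyl]-1-[(2R,3S)-5,7-bis(benzyloxy)-2-[3,4-bis(benzyloxy)phenyl]-8-bromo-3-hydroxychroman-6-yl]-3-[3,4-bis(benzyloxy)phenyl]prop-2-en-1-ol as both C1 epimers, via sodium phenoxide 8 (not isolated), via sodium alkoxide 9 (not isolated), via aryllithium 10 (not isolated)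
Conditions: 7 (1.2 equiv), NaH, THF, 0 °C; separately 4, NaH, THF, 0 °C, then n-BuLi (1.05 equiv), −78 °C; combine, −78 to −20 °C; H2O, pH 7 buffer
Reagents that add atoms: none
Why: 1,2-Addition of an aryllithium to an enone carbonyl after selective iodine–lithium exchange (far faster than bromine–lithium exchange at −78 °C), with both acidic protons removed beforehand by NaH so that no aryllithium is quenched; the carbinol stereocentre forms without control because step 6 erases it.

Step 6
Reactants: 11 (E)-1-[4-(benzyloxy)-2-hydroxyphenyl]-1-[(2R,3S)-5,7-bis(benzyloxy)-2-[3,4-bis(benzyloxy)phenyl]-8-bromo-3-hydroxychroman-6-yl]-3-[3,4-bis(benzyloxy)phenyl]prop-2-en-1-ol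
Product: 12 (2S)-7-(benzyloxy)-2-[3,4-bis(benzyloxy)phenyl]-4-[(2R,3S)-5,7-bis(benzyloxy)-2-[3,4-bis(benzyloxy)phenyl]-8-bromo-3-hydroxychroman-6-yl]-2H-chromene
Conditions: the appropriate enantiomer of 3,3'-bis(2,4,6-triisopropylphenyl)-1,1'-binaphthalene-2,2'-diyl N-triflylphosphoramide (5 mol %), 4 Å molecular sieves, toluene, −78 °C; Et3N quench
Reagents that add atoms: none
Why: The strong chiral Brønsted acid protonates the tertiary C4–OH, which is doubly benzylic and allylic, and loss of water gives the 1,1,3-triarylallyl cation (a protonated vinylogous ortho-quinone methide) as a contact ion pair with the chiral phosphoramide anion, to which the ring-A phenol is hydrogen-bonded before it attacks the C2 terminus. The closest known reaction type is the chiral N-triflylphosphoramide-catalysed intramolecular allylic substitution of ortho-(hydroxyallyl)phenols to 2H-chromenes through chiral contact ion pairs. Ring C closes in a 6-endo-trig mode on the allyl cation (equivalent to an ion-paired oxa-6π closure), while attack at C4 would need a four-membered ring and is excluded. The new stereocentre C2 is set by the chiral counter-anion, because the planar cation and the remote, twisted ring D offer no substrate bias. The step needs enantioface selection at C2 and O-cyclisation in preference to Friedel–Crafts indene formation; the ortho-phenol placed for six-membered closure, the benzyl caps on all other phenols, the low temperature and the base quench before warming should secure this and keep the benzylic, allylic C2–O1 bond of the product from re-ionising.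

Step 7
Reactants: 12 (2S)-7-(benzyloxy)-2-[3,4-bis(benzyloxy)phenyl]-4-[(2R,3S)-5,7-bis(benzyloxy)-2-[3,4-bis(benzyloxy)phenyl]-8-bromo-3-hydroxychroman-6-yl]-2H-chromene
Product: 14 (2R,3S,4S)-7-(benzyloxy)-2-[3,4-bis(benzyloxy)phenyl]-4-[(2R,3S)-5,7-bis(benzyloxy)-2-[3,4-bis(benzyloxy)phenyl]-8-bromo-3-hydroxychroman-6-yl]chroman-3-ol, via alkylborane 13 (not isolated)
Conditions: BH3·THF (excess), THF, 0 °C to rt, dark; then NaOH, H2O2, 0 °C
Reagents that add atoms: hydrogen peroxide, OO
Why: Hydroboration–oxidation, in which borane should add syn across C3=C4 from the face opposite the C2 aryl group with boron at the less hindered C3 (also favoured by the allylic O1 and the donor ring A on C4), and oxidation with retention then places the 3-OH trans to both aryl groups, so C3 and C4 are set from C2.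

Step 8
Reactants: 14 (2R,3S,4S)-7-(benzyloxy)-2-[3,4-bis(benzyloxy)phenyl]-4-[(2R,3S)-5,7-bis(benzyloxy)-2-[3,4-bis(benzyloxy)phenyl]-8-bromo-3-hydroxychroman-6-yl]chroman-3-ol
Product: 15 fisetinidol-(4α→6)-catechin
Conditions: H2 (1 atm), Pd(OH)2 on carbon, Et3N, THF/MeOH, rt
Reagents that add atoms: none
Why: Catalytic hydrogenolysis should cleave the seven benzyl ethers and, with triethylamine as HBr scavenger, the aryl C–Br bond, without touching the five stereocentres or the C4–C6 interflavan bond.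

Compound list
1 | (+)-catechin, (2R,3S)-2-(3,4-dihydroxyphenyl)chroman-3,5,7-triol | O[C@H]1Cc2c(O)cc(O)cc2O[C@@H]1c1ccc(O)c(O)c1 | starting material
2 | 5,7,3',4'-tetra-O-benzylcatechin, (2R,3S)-5,7-bis(benzyloxy)-2-[3,4-bis(benzyloxy)phenyl]chroman-3-ol | O[C@H]1Cc2c(OCc3ccccc3)cc(OCc3ccccc3)cc2O[C@@H]1c1ccc(OCc2ccccc2)c(OCc2ccccc2)c1 | intermediate
3 | 8-bromo-5,7,3',4'-tetra-O-benzylcatechin | O[C@H]1Cc2c(OCc3ccccc3)cc(OCc3ccccc3)c(Br)c2O[C@@H]1c1ccc(OCc2ccccc2)c(OCc2ccccc2)c1 | intermediate
4 | 8-bromo-6-iodo-5,7,3',4'-tetra-O-benzylcatechin | O[C@H]1Cc2c(OCc3ccccc3)c(I)c(OCc3ccccc3)c(Br)c2O[C@@H]1c1ccc(OCc2ccccc2)c(OCc2ccccc2)c1 | intermediate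
5 | 1-[4-(benzyloxy)-2-hydroxyphenyl]ethanone | CC(=O)c1ccc(OCc2ccccc2)cc1O | starting material
6 | 3,4-bis(benzyloxy)benzaldehyde | O=Cc1ccc(OCc2ccccc2)c(OCc2ccccc2)c1 | starting material
7 | (E)-1-[4-(benzyloxy)-2-hydroxyphenyl]-3-[3,4-bis(benzyloxy)phenyl]prop-2-en-1-one | Oc1cc(OCc2ccccc2)ccc1C(=O)/C=C/c1ccc(OCc2ccccc2)c(OCc2ccccc2)c1 | intermediate
8 | sodium phenoxide of 7 (not isolated) | [Na+].[O-]c1cc(OCc2ccccc2)ccc1C(=O)/C=C/c1ccc(OCc2ccccc2)c(OCc2ccccc2)c1 | intermediate
9 | sodium 3-alkoxide of 4 (not isolated) | [Na+].[O-][C@H]1Cc2c(OCc3ccccc3)c(I)c(OCc3ccccc3)c(Br)c2O[C@@H]1c1ccc(OCc2ccccc2)c(OCc2ccccc2)c1 | intermediate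
10 | 6-lithio-8-bromo-5,7,3',4'-tetra-O-benzylcatechin sodium 3-alkoxide (not isolated) | [Na+].[O-][C@H]1Cc2c(OCc3ccccc3)c([Li])c(OCc3ccccc3)c(Br)c2O[C@@H]1c1ccc(OCc2ccccc2)c(OCc2ccccc2)c1 | intermediate
11 | (E)-1-[4-(benzyloxy)-2-hydroxyphenyl]-1-[(2R,3S)-5,7-bis(benzyloxy)-2-[3,4-bis(benzyloxy)phenyl]-8-bromo-3-hydroxychroman-6-yl]-3-[3,4-bis(benzyloxy)phenyl]prop-2-en-1-ol, both C1 epimers | Oc1cc(OCc2ccccc2)ccc1C(O)(/C=C/c1ccc(OCc2ccccc2)c(OCc2ccccc2)c1)c1c(OCc3ccccc3)c(Br)c2c(c1OCc1ccccc1)C[C@H](O)[C@@H](c1ccc(OCc3ccccc3)c(OCc3ccccc3)c1)O2 | intermediate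
12 | (2S)-7-(benzyloxy)-2-[3,4-bis(benzyloxy)phenyl]-4-[(2R,3S)-5,7-bis(benzyloxy)-2-[3,4-bis(benzyloxy)phenyl]-8-bromo-3-hydroxychroman-6-yl]-2H-chromene | c1ccccc1COc1ccc2c(c1)O[C@H](c1ccc(OCc3ccccc3)c(OCc3ccccc3)c1)C=C2c1c(OCc3ccccc3)c(Br)c2c(c1OCc1ccccc1)C[C@H](O)[C@@H](c1ccc(OCc3ccccc3)c(OCc3ccccc3)c1)O2 | intermediate
13 | C3-borane adduct of 12 with the lower 3-OH as its O-borane (not isolated); boron on C3 and hydrogen on C4, both on the face opposite the C2 aryl group | c1ccccc1COc1ccc2c(c1)O[C@H](c1ccc(OCc3ccccc3)c(OCc3ccccc3)c1)[C@@H](B)[C@@H]2c1c(OCc3ccccc3)c(Br)c2c(c1OCc1ccccc1)C[C@H](OB)[C@@H](c1ccc(OCc3ccccc3)c(OCc3ccccc3)c1)O2 | intermediate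
14 | (2R,3S,4S)-7-(benzyloxy)-2-[3,4-bis(benzyloxy)phenyl]-4-[(2R,3S)-5,7-bis(benzyloxy)-2-[3,4-bis(benzyloxy)phenyl]-8-bromo-3-hydroxychroman-6-yl]chroman-3-ol | c1ccccc1COc1ccc2c(c1)O[C@H](c1ccc(OCc3ccccc3)c(OCc3ccccc3)c1)[C@@H](O)[C@@H]2c1c(OCc3ccccc3)c(Br)c2c(c1OCc1ccccc1)C[C@H](O)[C@@H](c1ccc(OCc3ccccc3)c(OCc3ccccc3)c1)O2 | intermediate
15 | fisetinidol-(4α→6)-catechin, (2R,3S,4S)-2-(3,4-dihydroxyphenyl)-4-[(2R,3S)-2-(3,4-dihydroxyphenyl)-3,5,7-trihydroxychroman-6-yl]chroman-3,7-diol | Oc1ccc2c(c1)O[C@H](c1ccc(O)c(O)c1)[C@@H](O)[C@@H]2c1c(O)cc2c(c1O)C[C@H](O)[C@@H](c1ccc(O)c(O)c1)O2 | target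

Total step count: 8. Longest linear sequence: 7 steps (1 → 2 → 3 → 4 → 11 → 12 → 14 → 15, that is steps 1, 2, 3, 5, 6, 7 and 8).

Steps most likely to fail

Step 6. Enantiofacial control at C2 may be lost through uncatalysed background ionisation and cyclisation of the very labile alcohol, or the product may racemise by re-ionisation of its C2–O1 bond. The fallback builds ring C by the classical stereospecific sequence and attaches the catechin unit afterwards; it sets out from 7 and 3 and comes back at 14.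
- 7 is converted with MOMCl and NaH into its 2'-O-methoxymethyl ether F1.
- Julia–Colonna epoxidation (poly-L-leucine, urea–H2O2, DBU, THF) should give the (αR,βS)-epoxy ketone F2.
- HCl in MeOH removes the acetal, and the freed phenol opens the epoxide at the benzylic carbon with inversion. This closes ring C through the same O1–C2 bond and should give the (2R,3R)-dihydroflavonol F3.
- NaBH4 reduces the ketone to the 2,3-trans-3,4-trans flavan-3,4-diol F4.
- TiCl4 in CH2Cl2 ionises the C4–OH of F4, and the C8-capped nucleophile 3 attacks through C6, trans to the 3-OH, to give 14.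

Step 5. The addition may stall or turn 1,4-selective, because the ortho-phenoxide makes the enone carbonyl a vinylogous carboxylate, and the hindered aryllithium may be protonated instead. The fallback masks the phenol so that a normal enone carbonyl is attacked; it sets out from 7 (with aryllithium 10 made from 4 as in step 5) and comes back at 11.
- 7 is silylated with TBSOTf and 2,6-lutidine to the 2'-O-tert-butyldimethylsilyl chalcone F5.
- Addition of 10 at −78 °C should give the silyl-protected carbinol F6; migration of silicon to the tertiary alkoxide would be harmless.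
- Bu4NF in THF removes silicon under basic conditions and delivers 11.

Step 7. Borane may add sluggishly to the hindered trisubstituted C3=C4 bond or with insufficient facial selectivity. The fallback replaces the concerted syn-addition by epoxidation and stereoretentive hydrogenolysis; it sets out from 12 and comes back at 14.
- 12 is epoxidised with dimethyldioxirane in acetone at −40 °C on the face opposite the C2 aryl group to the 3,4-epoxide F7.
- F7 is hydrogenolysed over Raney Ni (H2, EtOH), a catalyst known to cleave benzylic C–O bonds with retention. Hydrogen should then take the place of the epoxide oxygen at C4, leaving the ring-D aryl group trans to the 3-OH, which gives 14.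
- Any loss of benzyl ethers or of the C–Br bond at this stage is harmless, because step 8 removes both.

Further compounds
F1 | step 6 | (E)-1-[4-(benzyloxy)-2-(methoxymethoxy)phenyl]-3-[3,4-bis(benzyloxy)phenyl]prop-2-en-1-one | COCOc1cc(OCc2ccccc2)ccc1C(=O)/C=C/c1ccc(OCc2ccccc2)c(OCc2ccccc2)c1
F2 | step 6 | (αR,βS)-epoxide of F1, [4-(benzyloxy)-2-(methoxymethoxy)phenyl] [(2R,3S)-3-[3,4-bis(benzyloxy)phenyl]oxiran-2-yl] ketone | COCOc1cc(OCc2ccccc2)ccc1C(=O)[C@@H]1O[C@H]1c1ccc(OCc2ccccc2)c(OCc2ccccc2)c1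
F3 | step 6 | (2R,3R)-7-(benzyloxy)-2-[3,4-bis(benzyloxy)phenyl]-3-hydroxychroman-4-one | c1ccccc1COc1ccc2c(c1)O[C@H](c1ccc(OCc3ccccc3)c(OCc3ccccc3)c1)[C@@H](O)C2=O
F4 | step 6 | (2R,3S,4R)-7-(benzyloxy)-2-[3,4-bis(benzyloxy)phenyl]chroman-3,4-diol | c1ccccc1COc1ccc2c(c1)O[C@H](c1ccc(OCc3ccccc3)c(OCc3ccccc3)c1)[C@@H](O)[C@@H]2O
F5 | step 5 | (E)-1-[4-(benzyloxy)-2-(tert-butyldimethylsilyloxy)phenyl]-3-[3,4-bis(benzyloxy)phenyl]prop-2-en-1-one | CC(C)(C)[Si](C)(C)Oc1cc(OCc2ccccc2)ccc1C(=O)/C=C/c1ccc(OCc2ccccc2)c(OCc2ccccc2)c1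
F6 | step 5 | 2'-O-tert-butyldimethylsilyl ether of 11, both C1 epimers | CC(C)(C)[Si](C)(C)Oc1cc(OCc2ccccc2)ccc1C(O)(/C=C/c1ccc(OCc2ccccc2)c(OCc2ccccc2)c1)c1c(OCc3ccccc3)c(Br)c2c(c1OCc1ccccc1)C[C@H](O)[C@@H](c1ccc(OCc3ccccc3)c(OCc3ccccc3)c1)O2
F7 | step 7 | 3,4-epoxide of 12 with the oxirane oxygen on the face opposite the C2 aryl group | c1ccccc1COc1ccc2c(c1)O[C@H](c1ccc(OCc3ccccc3)c(OCc3ccccc3)c1)[C@H]3O[C@]32c1c(OCc3ccccc3)c(Br)c2c(c1OCc1ccccc1)C[C@H](O)[C@@H](c1ccc(OCc3ccccc3)c(OCc3ccccc3)c1)O2
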